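## Retrosynthetic overview
1. The target is the acetate of a cis-epoxy alcohol. That alcohol comes from an epoxide-directed, chemoselective hydride reduction of the C4 ketone of an epoxy-enedione, itself unmasked from an epoxy-dienone monoketal.
2. The epoxide and its absolute configuration come from catalytic asymmetric nucleophilic epoxidation of the farnesylated quinone monoketal, at the α-farnesyl/β-H enone.
3. Key disconnection: Stille coupling of an α-stannyl quinone monoketal (from 1,4-cyclohexanedione by iterative dehydrogenation and cuprate addition) with (E,E)-farnesyl bromide. The bromide is built from prenyl bromide and methyl acetoacetate by two rounds of alkylation, enol-phosphate formation and cuprate substitution.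
4. Ring order: the carbocycle is present from the first ring-branch starting material. The only ring formed after the coupling is the oxirane (step 21), and it is formed before the C4 alcohol is set.

Assumption: the cinchona-amine pseudo-enantiomer that delivers the epoxide face drawn in the target is used in step 21, and the farnesyl geometry is (2E,6E) as in the SMILES.

## Route

**Step 1**
Reactants: 1 methyl acetoacetate; 2 prenyl bromide
Product: 3 methyl 7-methyl-3-oxooct-6-enoate
Conditions: NaH, THF, 0 °C; n-BuLi, −10 °C; then 2, −78 → 0 °C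
Reagents that add atoms: none
Why: The dianion of 1 alkylates at the more nucleophilic γ-carbon (SN2 alkylation of an acetoacetate dianion). No stereocenter is formed.

**Step 2**
Reactants: 3
Product: 4 methyl (Z)-3-(diethoxyphosphoryloxy)-7-methylocta-2,6-dienoate
Conditions: NaH, THF, 0 °C; then (EtO)2P(O)Cl, 0 °C → rt
Reagents that add atoms: diethyl chlorophosphate, CCOP(=O)(Cl)OCC
Why: The chelated (Z)-sodium enolate is O-phosphorylated, so OP and CO2Me end up cis. This sets the alkene geometry used in step 3.

**Step 3**
Reactants: 4
Product: 5 methyl (E)-geranate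
Conditions: Me2CuLi (from MeLi, CuI), Et2O, −78 → −20 °C
Reagents that add atoms: lithium dimethylcuprate, C[Cu-]C.[Li+]
Why: Cuprate substitution of the enol phosphate proceeds with retention (Weiler alkene synthesis). Me lands cis to the ester, so the chain is trans and the alkene is E.

**Step 4**
Reactants: 5
Product: 6 geraniol
Conditions: DIBAL-H (2.5 equiv), CH2Cl2, −78 °C
Reagents that add atoms: none
Why: 1,2-Reduction of the ester to the allylic alcohol; the alkenes are untouched.

**Step 5**
Reactants: 6
Product: 7 geranyl bromide
Conditions: PBr3, Et2O, 0 °C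
Reagents that add atoms: phosphorus tribromide, BrP(Br)Br
Why: SN2 bromination of a primary allylic alcohol with retention of the E geometry. The bromide is used immediately.

**Step 6**
Reactants: 1 methyl acetoacetate; 7 geranyl bromide
Product: 8 methyl (6E)-7,11-dimethyl-3-oxododeca-6,10-dienoate
Conditions: NaH, THF, 0 °C; n-BuLi, −10 °C; then 7, −78 → 0 °C
Reagents that add atoms: none
Why: Same γ-alkylation of the acetoacetate dianion as step 1, now with the allylic bromide. The E geometry is retained.

**Step 7**
Reactants: 8
Product: 9 methyl (Z)-3-(diethoxyphosphoryloxy)-7,11-dimethyldodeca-2,6,10-trienoate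
Conditions: NaH, THF, 0 °C; then (EtO)2P(O)Cl
Reagents that add atoms: diethyl chlorophosphate, CCOP(=O)(Cl)OCC
Why: Same chelation-controlled (Z)-enol phosphate formation as step 2.

**Step 8**
Reactants: 9
Product: 10 methyl (2E,6E)-farnesoate
Conditions: Me2CuLi, Et2O, −78 → −20 °C
Reagents that add atoms: lithium dimethylcuprate, C[Cu-]C.[Li+]
Why: Substitution with retention gives the (2E) trisubstituted ester. The 6E alkene is carried through from step 6.

**Step 9**
Reactants: 10
Product: 11 (2E,6E)-farnesol
Conditions: DIBAL-H (2.5 equiv), CH2Cl2, −78 °C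
Reagents that add atoms: none
Why: Chemoselective ester reduction; all three alkenes survive.

**Step 10**
Reactants: 11
Product: 12 (2E,6E)-farnesyl bromide
Conditions: PBr3, Et2O, 0 °C
Reagents that add atoms: phosphorus tribromide, BrP(Br)Br
Why: SN2 bromination of the primary allylic alcohol with the geometry retained.

**Step 11**
Reactants: 13 1,4-cyclohexanedione
Product: 14 4,4-dimethoxycyclohexan-1-one
Conditions: HC(OMe)3 (0.9 equiv), TsOH (cat.), MeOH, rt
Reagents that add atoms: trimethyl orthoformate, COC(OC)OC
Why: Mono-ketalization of a symmetric dione, controlled by stoichiometry. No stereocenter is formed.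

**Step 12**
Reactants: 14
Product: 15 trimethyl[(4,4-dimethoxycyclohex-1-en-1-yl)oxy]silane
Conditions: LDA, THF, −78 °C; then TMSCl
Reagents that add atoms: chlorotrimethylsilane, C[Si](C)(C)Cl
Why: Kinetic enolization of the symmetric ketone; the ketal is base-stable.

**Step 13**
Reactants: 15
Product: 16 4,4-dimethoxycyclohex-2-en-1-one
Conditions: Pd(OAc)2 (1.1 equiv), MeCN, 25 °C
Reagents that add atoms: none
Why: Saegusa–Ito oxidation of the silyl enol ether (β-hydride elimination) installs the enone.

**Step 14**
Reactants: 16
Product: 17 silyl enol ether of 4,4-dimethoxy-3-methylcyclohexanone (racemic at C3)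
Conditions: Me2CuLi, TMSCl, THF, −78 °C
Reagents that add atoms: lithium dimethylcuprate, C[Cu-]C.[Li+]; chlorotrimethylsilane, C[Si](C)(C)Cl
Why: Cuprate 1,4-addition at the β-carbon next to the ketal, with the enolate trapped as TMS ether. The new Me-bearing stereocenter is racemic and is destroyed in step 15.

**Step 15**
Reactants: 17
Product: 18 4,4-dimethoxy-3-methylcyclohex-2-en-1-one
Conditions: Pd(OAc)2 (1.1 equiv), MeCN, 25 °C
Reagents that add atoms: none
Why: Saegusa–Ito oxidation restores the enone. The C3 stereocenter becomes sp2, so the material is achiral again.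

**Step 16**
Reactants: 18
Product: 19 silyl dienol ether of 18 (1-silyloxy-diene from α′-deprotonation)
Conditions: LDA, THF, −78 °C; then TMSCl
Reagents that add atoms: chlorotrimethylsilane, C[Si](C)(C)Cl
Why: Kinetic α′-deprotonation of a β-methyl enone occurs at C6 (the ring CH2), not at the γ-methyl.

**Step 17**
Reactants: 19
Product: 20 4,4-dimethoxy-3-methylcyclohexa-2,5-dien-1-one (quinone monoketal)
Conditions: Pd(OAc)2 (1.1 equiv), MeCN, 25 °C
Reagents that add atoms: none
Why: Second Saegusa–Ito oxidation. The quaternary ketal carbon prevents aromatization.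

**Step 18**
Reactants: 20
Product: 21 6-iodo-4,4-dimethoxy-3-methylcyclohexa-2,5-dien-1-one
Conditions: I2, pyridine, CCl4/CH2Cl2, 0 °C → rt
Reagents that add atoms: iodine, II
Why: α-Iodination of an enone by pyridine addition, iodination and elimination (Johnson). It occurs on the β-unsubstituted enone, because pyridine adds at the unhindered CH and not at the β-methyl carbon.

**Step 19**
Reactants: 21
Product: 22 4,4-dimethoxy-3-methyl-6-(trimethylstannyl)cyclohexa-2,5-dien-1-one
Conditions: (Me3Sn)2, Pd(PPh3)4 (5 mol %), THF, 60 °C
Reagents that add atoms: hexamethylditin, C[Sn](C)(C)[Sn](C)(C)C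
Why: Pd-catalyzed iodide-to-stannane exchange (Stille-type stannylation); the ketal and enones are inert.

**Step 20**
Reactants: 22; 12
Product: 23 6-[(2E,6E)-farnesyl]-4,4-dimethoxy-3-methylcyclohexa-2,5-dien-1-one
Conditions: Pd(PPh3)4 (5 mol %), CuI (10 mol %), LiCl, DMF, 40 °C
Reagents that add atoms: none
Why: Stille coupling of a vinylstannane with a primary allylic bromide. The bond forms at the unhindered allylic terminus with retention of the E,E geometry. This joins the two fragments.

**Step 21**
Reactants: 23
Product: 24 (1R,6S)-5,5-dimethoxy-4-methyl-1-farnesyl-7-oxabicyclo[4.1.0]hept-3-en-2-one; SMILES in the compound list (epoxide faces as in the target)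
Conditions: 30 % aq. H2O2, 9-amino-9-deoxy-epi-quinidine·2 TFA (20 mol %), 1,4-dioxane, 25 °C
Reagents that add atoms: hydrogen peroxide, OO
Why: Iminium-activated nucleophilic (Weitz–Scheffer-type) epoxidation. HOO⁻ adds to C3, the β-H carbon of the α-farnesyl enone, which is more electrophilic than the β-methyl enone. The chiral amine sets the epoxide face (C2 and C3); the ketal carbon is achiral, so there is no competing substrate bias.

**Step 22**
Reactants: 24
Product: 25 (1R,6S)-1-farnesyl-4-methyl-7-oxabicyclo[4.1.0]hept-3-ene-2,5-dione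
Conditions: I2 (10 mol %), acetone, 40 °C
Reagents that add atoms: acetone, CC(C)=O (supplies the carbonyl O by transketalization)
Why: Neutral transketalization removes the ketal without acid, protecting the epoxide and the farnesyl alkenes. No stereocenter changes.

**Step 23**
Reactants: 25
Product: 26 (1R,5R,6R)-5-hydroxy-4-methyl-1-farnesyl-7-oxabicyclo[4.1.0]hept-3-en-2-one
Conditions: NaBH4 (1 equiv), CeCl3·7H2O (1 equiv), MeOH/CH2Cl2, −78 °C
Reagents that add atoms: none
Why: Luche 1,2-reduction of the C5 carbonyl, which is less hindered than the C2 ketone next to the quaternary farnesyl-bearing carbon. Hydride arrives anti to the epoxide oxygen, so the new C5–OH is cis to the epoxide and (5R).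

**Step 24**
Reactants: 26
Product: 27 target, (1R,5R,6R)-5-acetoxy-4-methyl-1-[(2E,6E)-3,7,11-trimethyldodeca-2,6,10-trien-1-yl]-7-oxabicyclo[4.1.0]hept-3-en-2-one
Conditions: Ac2O, pyridine, DMAP (cat.), CH2Cl2, 0 °C
Reagents that add atoms: acetic anhydride, CC(=O)OC(C)=O
Why: O-Acetylation of the secondary alcohol with retention; no stereocenter is touched.

## Compound list
1 | methyl acetoacetate | COC(=O)CC(C)=O | starting material
2 | prenyl bromide | CC(C)=CCBr | starting material
3 | methyl 7-methyl-3-oxooct-6-enoate | COC(=O)CC(=O)CCC=C(C)C | intermediate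
4 | methyl (Z)-3-(diethoxyphosphoryloxy)-7-methylocta-2,6-dienoate | COC(=O)/C=C(\OP(=O)(OCC)OCC)CCC=C(C)C | intermediate
5 | methyl (E)-geranate | COC(=O)/C=C(\C)CCC=C(C)C | intermediate
6 | geraniol | OC/C=C(\C)CCC=C(C)C | intermediate
7 | geranyl bromide | BrC/C=C(\C)CCC=C(C)C | intermediate
8 | methyl (6E)-7,11-dimethyl-3-oxododeca-6,10-dienoate | COC(=O)CC(=O)CC/C=C(\C)CCC=C(C)C | intermediate
9 | methyl (Z)-3-(diethoxyphosphoryloxy)-7,11-dimethyldodeca-2,6,10-trienoate | COC(=O)/C=C(\OP(=O)(OCC)OCC)CC/C=C(\C)CCC=C(C)C | intermediate
10 | methyl (2E,6E)-farnesoate | COC(=O)/C=C(\C)CC/C=C(\C)CCC=C(C)C | intermediate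
11 | (2E,6E)-farnesol | OC/C=C(\C)CC/C=C(\C)CCC=C(C)C | intermediate
12 | (2E,6E)-farnesyl bromide | BrC/C=C(\C)CC/C=C(\C)CCC=C(C)C | intermediate
13 | 1,4-cyclohexanedione | O=C1CCC(=O)CC1 | starting material
14 | 4,4-dimethoxycyclohexan-1-one | COC1(OC)CCC(=O)CC1 | intermediate
15 | TMS enol ether of 14 | COC1(OC)CCC(O[Si](C)(C)C)=CC1 | intermediate
16 | 4,4-dimethoxycyclohex-2-en-1-one | COC1(OC)CCC(=O)C=C1 | intermediate
17 | TMS enol ether of 4,4-dimethoxy-3-methylcyclohexanone (racemic) | COC1(OC)C(C)C=C(O[Si](C)(C)C)CC1 | intermediate
18 | 4,4-dimethoxy-3-methylcyclohex-2-en-1-one | COC1(OC)C(C)=CC(=O)CC1 | intermediate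
19 | silyl dienol ether of 18 | COC1(OC)C(C)=CC(O[Si](C)(C)C)=CC1 | intermediate
20 | 4,4-dimethoxy-3-methylcyclohexa-2,5-dien-1-one | COC1(OC)C(C)=CC(=O)C=C1 | intermediate
21 | 6-iodo-4,4-dimethoxy-3-methylcyclohexa-2,5-dien-1-one | COC1(OC)C(C)=CC(=O)C(I)=C1 | intermediate
22 | 4,4-dimethoxy-3-methyl-6-(trimethylstannyl)cyclohexa-2,5-dien-1-one | COC1(OC)C(C)=CC(=O)C([Sn](C)(C)C)=C1 | intermediate
23 | 6-farnesyl-4,4-dimethoxy-3-methylcyclohexa-2,5-dien-1-one | COC1(OC)C(C)=CC(=O)C(C/C=C(\C)CC/C=C(\C)CCC=C(C)C)=C1 | intermediate
24 | epoxy-dienone monoketal (1R,6S) | COC1(OC)C(C)=CC(=O)[C@]2(C/C=C(\C)CC/C=C(\C)CCC=C(C)C)O[C@H]12 | intermediate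
25 | epoxy-enedione (1R,6S) | O=C1C(C)=CC(=O)[C@]2(C/C=C(\C)CC/C=C(\C)CCC=C(C)C)O[C@H]12 | intermediate
26 | cis-epoxy alcohol (1R,5R,6R) | O[C@@H]1C(C)=CC(=O)[C@]2(C/C=C(\C)CC/C=C(\C)CCC=C(C)C)O[C@H]12 | intermediate
27 | target acetate (1R,5R,6R) | CC(=O)O[C@@H]1C(C)=CC(=O)[C@]2(C/C=C(\C)CC/C=C(\C)CCC=C(C)C)O[C@H]12 | target

## Totals
Total steps: 24. Longest linear sequence: 15 (steps 1–10, then 20–24). The ring branch (steps 11–19) is 9 steps, so its path to the target is 14.

## Three steps most likely to fail
1. **Step 21, asymmetric epoxidation.** The enantioselectivity of amine-catalyzed epoxidation on a quinone monoketal is not established.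
   Fallback: epoxidize 23 racemically (H2O2, NaOH) and carry the racemate to 26. Resolve there by lipase-catalyzed acetylation (vinyl acetate), which gives 27 directly and leaves the unwanted enantiomer of 26 unchanged.
2. **Step 22, ketal removal next to the epoxide.** The oxocarbenium is destabilized by the adjacent epoxide, so cleavage may be slow or open the oxirane.
   Fallback: reorder the sequence. Hydrolyze the ketal of 23 first (facile for a dienone ketal) to give the 2-farnesyl-5-methylquinone, then run the organocatalytic epoxidation on the quinone. This relies on the α-farnesyl/β-H enone electronics for regiochemistry.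
3. **Step 23, regio- and diastereoselective reduction.** Hydride may attack C2 instead of C5, or arrive syn to the epoxide.
   Fallback: screen ketoreductase enzymes on 25 for C5-selective reduction. Alternatively, accept the trans alcohol and invert it by Mitsunobu reaction with p-nitrobenzoic acid, then methanolysis and step 24.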